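**Plan**

- Retrosynthetic cuts: first the two MOM ethers; then, in the pyranone ring (O1, C2, C3, C4, C4a, C8a), the C3–C4 bond, with C3 folded back as an iodomethyl group on C2 so that C2 is bonded directly to the carbonyl carbon (a 2-aryl-benzofuran-3(2H)-one); then C3 itself (CH2I2), the C2–aryl bond (ketone α-arylation) and the C8–prenyl bond (back to an O-prenyl ether).
- Forward order: the A ring is bought as a benzofuranone and prenyl is moved from O4 to C7 by Claisen–Cope; the B-ring chromene is made separately (chromanone → chromene); the halves are joined at C2; the five-membered furanone is enlarged by one carbon to the six-membered pyranone; the MOM groups come off last.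
- Enabling feature: C2 carries both the ring oxygen O1 and the B-ring aryl, so a C2 radical is benzylic and α-oxygenated. This drives a 1,2-acyl shift from C2 to an exocyclic CH2 radical irreversibly toward the six-membered ring.
- Stereochemistry: the only stereocentre, C2, is created in the ring enlargement by H-atom transfer from a chiral thiol catalyst to the planar C2 radical (Re face gives 2S). The quaternary centre of the precursor is racemic and is erased, and no later step touches C2.

Key step: step 10

Remark: compounds 1, 3, 8 and 9 are taken as purchased; the chiral thiol in step 10 is a catalyst, and the antipode that gives Re-face delivery has to be found by screening.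

**Step 1**
Reactants: 1 4,6-dihydroxybenzofuran-3(2H)-one
Product: 2 4-hydroxy-6-methoxybenzofuran-3(2H)-one
Conditions: Me2SO4 (1.05 equiv), K2CO3 (1.1 equiv), DMF, 0 °C to rt
Reagents that add atoms: dimethyl sulfate, COS(=O)(=O)OC
Why: Selective Williamson O-methylation should occur at the 6-OH, which is para to the ketone and more acidic, while the 4-OH is held in a hydrogen bond to C3=O.

**Step 2**
Reactants: 2 4-hydroxy-6-methoxybenzofuran-3(2H)-one; 3 3-methylbut-2-en-1-ol (prenol)
Product: 4 6-methoxy-4-[(3-methylbut-2-en-1-yl)oxy]benzofuran-3(2H)-one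
Conditions: PPh3, DIAD, THF, 0 °C to rt
Reagents that add atoms: none
Why: Mitsunobu etherification alkylates the chelated phenol under neutral conditions and so avoids enolate alkylation at the acidic C2 methylene.

**Step 3**
Reactants: 4 6-methoxy-4-[(3-methylbut-2-en-1-yl)oxy]benzofuran-3(2H)-one
Product: 6 4-hydroxy-6-methoxy-7-(3-methylbut-2-en-1-yl)benzofuran-3(2H)-one, via Claisen dienone 5 (not isolated)
Conditions: Eu(fod)3 (10 mol %), CHCl3, 70 °C, sealed tube
Reagents that add atoms: none
Why: A europium-chelated tandem aromatic Claisen/Cope (para-Claisen) rearrangement, known for aryl prenyl ethers peri to a carbonyl, should carry the prenyl group from O4 through C5 to C7 (para to O4) and then re-aromatise.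

**Step 4**
Reactants: 6 4-hydroxy-6-methoxy-7-(3-methylbut-2-en-1-yl)benzofuran-3(2H)-one
Product: 7 6-methoxy-4-(methoxymethoxy)-7-(3-methylbut-2-en-1-yl)benzofuran-3(2H)-one
Conditions: MOMCl, i-Pr2NEt, CH2Cl2, 0 °C to rt
Reagents that add atoms: chloromethyl methyl ether, COCCl
Why: MOM ether formation with a hindered amine base masks the phenol for the base-mediated steps without forming the C2 enolate.

**Step 5**
Reactants: 8 4-bromobenzene-1,3-diol; 9 3-methylbut-2-enoic acid
Product: 11 6-bromo-7-hydroxy-2,2-dimethylchroman-4-one, via aryl enone 10 (not isolated)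
Conditions: MeSO3H/P2O5 (as solvent), 70 °C
Reagents that add atoms: none
Why: Friedel–Crafts acylation at the only unhindered doubly activated carbon (C6 of the bromoresorcinol), followed by intramolecular oxa-Michael addition of the ortho hydroxyl, fixes the linear 6-bromo-7-hydroxy pattern.

**Step 6**
Reactants: 11 6-bromo-7-hydroxy-2,2-dimethylchroman-4-one
Product: 13 6-bromo-2,2-dimethyl-2H-chromen-7-ol, via chromane-4,7-diol 12 (not isolated)
Conditions: NaBH4, MeOH/THF, 0 °C to rt; then p-TsOH·H2O (cat.), toluene, 80 °C
Reagents that add atoms: none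
Why: Borohydride reduction and acid-catalysed E1 dehydration of the benzylic alcohol is the standard chromanone-to-2H-chromene conversion.

**Step 7**
Reactants: 13 6-bromo-2,2-dimethyl-2H-chromen-7-ol
Product: 14 6-bromo-7-(methoxymethoxy)-2,2-dimethyl-2H-chromene
Conditions: MOMCl, i-Pr2NEt, CH2Cl2, 0 °C to rt
Reagents that add atoms: chloromethyl methyl ether, COCCl
Why: MOM ether formation protects the phenol ortho to bromine with a small group that should not block the later cross-coupling.

**Step 8**
Reactants: 7 6-methoxy-4-(methoxymethoxy)-7-(3-methylbut-2-en-1-yl)benzofuran-3(2H)-one; 14 6-bromo-7-(methoxymethoxy)-2,2-dimethyl-2H-chromene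
Product: 15 rac-6-methoxy-4-(methoxymethoxy)-2-[7-(methoxymethoxy)-2,2-dimethyl-2H-chromen-6-yl]-7-(3-methylbut-2-en-1-yl)benzofuran-3(2H)-one
Conditions: Pd(OAc)2 (5 mol %), XPhos (10 mol %), K3PO4, toluene, 80 °C, argon
Reagents that add atoms: none
Why: Palladium-catalysed ketone α-arylation of the acidic α-aryloxy ketone joins the two halves at C2; the new centre is racemic and is erased in step 10.

**Step 9**
Reactants: 15 rac-2-aryl-benzofuran-3(2H)-one (as above)
Product: 16 rac-2-(iodomethyl)-6-methoxy-4-(methoxymethoxy)-2-[7-(methoxymethoxy)-2,2-dimethyl-2H-chromen-6-yl]-7-(3-methylbut-2-en-1-yl)benzofuran-3(2H)-one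
Conditions: NaH, CH2I2 (excess), THF/DMPU, 0 °C to rt
Reagents that add atoms: diiodomethane, ICI
Why: C-alkylation of the soft, aryl-stabilised enolate with excess diiodomethane installs the future C3 as an iodomethyl group on C2, the standard way to make a Dowd–Beckwith precursor.

**Step 10**
Reactants: 16 rac-2-(iodomethyl)-2-aryl-benzofuran-3(2H)-one (as above)
Product: 17 (2S)-7-methoxy-5-(methoxymethoxy)-2-[7-(methoxymethoxy)-2,2-dimethyl-2H-chromen-6-yl]-8-(3-methylbut-2-en-1-yl)chroman-4-one
Conditions: 4CzIPN (2 mol %), Et3N (3 equiv), chiral Cys-containing β-turn peptide thiol (10 mol %), MeCN (0.02 M), blue LEDs, 0 °C; aqueous work-up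
Reagents that add atoms: none
Why: Proposed new method: an α-aminoalkyl radical formed from Et3N by the photocatalyst abstracts iodine from 16, the primary radical adds 3-exo-trig to the C3 ketone carbon, and the cyclopropyloxy radical opens by β-scission of the old C2–C(=O) bond, a 1,2-acyl shift (Dowd–Beckwith one-carbon ring enlargement) that turns the five-membered furanone into the six-membered pyranone. The closest known reactions are Dowd–Beckwith expansions of 2-halomethyl benzo-fused cycloalkanones, amine-mediated photocatalytic halogen-atom-transfer dehalogenation, and enantioselective hydrogen-atom transfer from chiral thiols to prochiral α-heteroatom radicals; joining them on a 2-aryl-benzofuran-3(2H)-one with an enantio-determining H-transfer is the untested part. The only new stereocentre, C2, forms when the planar ring-enlarged radical takes H from the thiol on its Re face (giving 2S), so it is under catalyst control, with the C4 carbonyl and ring oxygen as hydrogen-bond acceptors for docking the peptide. The step needs rearrangement before H-transfer to the primary radical, opening of the cyclopropyloxy radical toward C2 and not back or by a neophyl aryl shift, and the thiol as the only H donor to the C2 radical. The substrate secures the first two because the C2 radical is both benzylic (B ring) and α to the ring oxygen, which makes the acyl shift fast and irreversible; the low thiol loading and a solvent that is not an H donor secure the third. The quaternary centre of 16 is destroyed in the shift, so racemic 16 suffices.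

**Step 11**
Reactants: 17 (2S)-bis-MOM flavanone (as above)
Product: 18 (2S)-5-hydroxy-2-(7-hydroxy-2,2-dimethyl-2H-chromen-6-yl)-7-methoxy-8-(3-methylbut-2-en-1-yl)chroman-4-one (maackiaflavanone A)
Conditions: ZnBr2, n-PrSH, CH2Cl2, 0 °C, short reaction time
Reagents that add atoms: none
Why: Lewis acid/thiol cleavage of aryl MOM ethers is fast, non-basic and free of protic acid, so the chromene, the prenyl group and the C2 centre (which epimerises only through base-induced ring opening) should survive.

**Compound list**

1 | 4,6-dihydroxybenzofuran-3(2H)-one | O=C1COc2cc(O)cc(O)c12 | starting material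
2 | 4-hydroxy-6-methoxybenzofuran-3(2H)-one | COc1cc(O)c2C(=O)COc2c1 | intermediate
3 | 3-methylbut-2-en-1-ol (prenol) | CC(C)=CCO | starting material
4 | 6-methoxy-4-[(3-methylbut-2-en-1-yl)oxy]benzofuran-3(2H)-one | COc1cc(OCC=C(C)C)c2C(=O)COc2c1 | intermediate
5 | 6-methoxy-5-(2-methylbut-3-en-2-yl)benzofuran-3,4(2H,5H)-dione (Claisen dienone, racemic) | COC1=CC2=C(C(=O)CO2)C(=O)C1C(C)(C)C=C | intermediate
6 | 4-hydroxy-6-methoxy-7-(3-methylbut-2-en-1-yl)benzofuran-3(2H)-one | COc1cc(O)c2C(=O)COc2c1CC=C(C)C | intermediate
7 | 6-methoxy-4-(methoxymethoxy)-7-(3-methylbut-2-en-1-yl)benzofuran-3(2H)-one | COc1cc(OCOC)c2C(=O)COc2c1CC=C(C)C | intermediate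
8 | 4-bromobenzene-1,3-diol | Oc1ccc(Br)c(O)c1 | starting material
9 | 3-methylbut-2-enoic acid | CC(C)=CC(=O)O | starting material
10 | 1-(5-bromo-2,4-dihydroxyphenyl)-3-methylbut-2-en-1-one | CC(C)=CC(=O)c1cc(Br)c(O)cc1O | intermediate
11 | 6-bromo-7-hydroxy-2,2-dimethylchroman-4-one | CC1(C)CC(=O)c2cc(Br)c(O)cc2O1 | intermediate
12 | 6-bromo-2,2-dimethylchromane-4,7-diol (racemic) | CC1(C)CC(O)c2cc(Br)c(O)cc2O1 | intermediate
13 | 6-bromo-2,2-dimethyl-2H-chromen-7-ol | CC1(C)C=Cc2cc(Br)c(O)cc2O1 | intermediate
14 | 6-bromo-7-(methoxymethoxy)-2,2-dimethyl-2H-chromene | COCOc1cc2OC(C)(C)C=Cc2cc1Br | intermediate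
15 | rac-6-methoxy-4-(methoxymethoxy)-2-[7-(methoxymethoxy)-2,2-dimethyl-2H-chromen-6-yl]-7-(3-methylbut-2-en-1-yl)benzofuran-3(2H)-one | COc1cc(OCOC)c2C(=O)C(Oc2c1CC=C(C)C)c1cc2C=CC(C)(C)Oc2cc1OCOC | intermediate
16 | rac-2-(iodomethyl)-6-methoxy-4-(methoxymethoxy)-2-[7-(methoxymethoxy)-2,2-dimethyl-2H-chromen-6-yl]-7-(3-methylbut-2-en-1-yl)benzofuran-3(2H)-one | COc1cc(OCOC)c2C(=O)C(CI)(Oc2c1CC=C(C)C)c1cc2C=CC(C)(C)Oc2cc1OCOC | intermediate
17 | (2S)-7-methoxy-5-(methoxymethoxy)-2-[7-(methoxymethoxy)-2,2-dimethyl-2H-chromen-6-yl]-8-(3-methylbut-2-en-1-yl)chroman-4-one | COc1cc(OCOC)c2c(c1CC=C(C)C)O[C@H](c1cc3c(cc1OCOC)OC(C)(C)C=C3)CC2=O | intermediate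
18 | maackiaflavanone A, (2S)-5-hydroxy-2-(7-hydroxy-2,2-dimethyl-2H-chromen-6-yl)-7-methoxy-8-(3-methylbut-2-en-1-yl)chroman-4-one | COc1cc(O)c2c(c1CC=C(C)C)O[C@H](c1cc3c(cc1O)OC(C)(C)C=C3)CC2=O | target

**Step count and risks**

Total steps: 11. Longest linear sequence: 8 (steps 1–4, then 8–11); the B-ring branch is steps 5–7.

Steps most likely to fail:

1. Step 10. The final H-atom transfer may discriminate poorly between the two faces of the C2 radical, and the thiyl radical may re-abstract the C2–H of the product and erode its enantiomeric purity; premature H-transfer to the primary radical is a further loss channel. The fallback sets out from 16 and uses known chemistry. A tin hydride Dowd–Beckwith expansion (Bu3SnH by slow addition, AIBN, benzene, 80 °C) should give the racemic protected flavanone rac-7-methoxy-5-(methoxymethoxy)-2-[7-(methoxymethoxy)-2,2-dimethyl-2H-chromen-6-yl]-8-(3-methylbut-2-en-1-yl)chroman-4-one F1. Kinetic resolution of F1 by Noyori–Ikariya asymmetric transfer hydrogenation ((R,R)-TsDPEN rhodium or ruthenium catalyst, HCO2H/Et3N, EtOAc, rt, stopped near half conversion) should reduce the 2R enantiomer to the cis alcohol (2R,4R)-7-methoxy-5-(methoxymethoxy)-2-[7-(methoxymethoxy)-2,2-dimethyl-2H-chromen-6-yl]-8-(3-methylbut-2-en-1-yl)chroman-4-ol F2. The unreduced 2S ketone is separated by chromatography and is compound 17, where the route is rejoined.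

2. Step 8. The benzofuranone enolate may self-condense or autoxidise under the basic conditions, and oxidative addition of the hindered, electron-rich bromide may be slow. The fallback reverses the logic to a carbene/boron coupling and sets out from 7 and 14. Regitz diazo transfer to 7 (p-ABSA, DBU, MeCN) should give 2-diazo-6-methoxy-4-(methoxymethoxy)-7-(3-methylbut-2-en-1-yl)benzofuran-3(2H)-one F3. Bromine–lithium exchange on 14 (n-BuLi, THF, −78 °C), quenching with B(OMe)3 and hydrolysis should give [7-(methoxymethoxy)-2,2-dimethyl-2H-chromen-6-yl]boronic acid F4. Metal-free coupling of F3 with F4 (used as its boroxine, i-Pr2NH, 1,2-dichloroethane, heat) proceeds by 1,2-aryl shift from boron to the diazo carbon with loss of N2 and then protodeboronation, and comes back to the route at 15.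

3. Step 9. The ambident enolate may alkylate on oxygen to give a 3-alkoxybenzofuran, react sluggishly with CH2I2, or bridge two enolates with one methylene. The fallback sets out from 15 and replaces alkylation by an aldol. Hydroxymethylation with aqueous formaldehyde (cat. Et3N, THF, rt) should give rac-2-(hydroxymethyl)-6-methoxy-4-(methoxymethoxy)-2-[7-(methoxymethoxy)-2,2-dimethyl-2H-chromen-6-yl]-7-(3-methylbut-2-en-1-yl)benzofuran-3(2H)-one F5. Garegg–Samuelsson iodination of F5 (I2, PPh3, imidazole, toluene, 80 °C) comes back to the route at 16.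

**Further compounds**

F1 | step 10 | rac-7-methoxy-5-(methoxymethoxy)-2-[7-(methoxymethoxy)-2,2-dimethyl-2H-chromen-6-yl]-8-(3-methylbut-2-en-1-yl)chroman-4-one | COc1cc(OCOC)c2c(c1CC=C(C)C)OC(c1cc3c(cc1OCOC)OC(C)(C)C=C3)CC2=O
F2 | step 10 | (2R,4R)-7-methoxy-5-(methoxymethoxy)-2-[7-(methoxymethoxy)-2,2-dimethyl-2H-chromen-6-yl]-8-(3-methylbut-2-en-1-yl)chroman-4-ol | COc1cc(OCOC)c2c(c1CC=C(C)C)O[C@@H](c1cc3c(cc1OCOC)OC(C)(C)C=C3)C[C@H]2O
F3 | step 8 | 2-diazo-6-methoxy-4-(methoxymethoxy)-7-(3-methylbut-2-en-1-yl)benzofuran-3(2H)-one | COc1cc(OCOC)c2C(=O)C(=[N+]=[N-])Oc2c1CC=C(C)C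
F4 | step 8 | [7-(methoxymethoxy)-2,2-dimethyl-2H-chromen-6-yl]boronic acid | COCOc1cc2OC(C)(C)C=Cc2cc1B(O)O
F5 | step 9 | rac-2-(hydroxymethyl)-6-methoxy-4-(methoxymethoxy)-2-[7-(methoxymethoxy)-2,2-dimethyl-2H-chromen-6-yl]-7-(3-methylbut-2-en-1-yl)benzofuran-3(2H)-one | COc1cc(OCOC)c2C(=O)C(CO)(Oc2c1CC=C(C)C)c1cc2C=CC(C)(C)Oc2cc1OCOC
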